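An easy step first: one electrophile and one nucleophile give one target and one acid set free. If the acid then ties up a second nucleophile and the target takes a second electrophile, each round costs two of each, so the two should fall one for one.

| flask | electrophile | nucleophile | remark | time |
|---|---|---|---|---|
| beta | 1 M | 1.8 M | run made earlier |  |
| delta | 2.2 M | 1.8 M | run made earlier |  |
| epsilon | 1.5 M | 2.7 M | run made earlier |  |
| flask | 1.5 M | 1.80 M |  | 12 min |

| run | time / min | electrophile / % | target / % |
|---|---|---|---|
| beta | 0.500 | 69.7 | 17.0 |
| beta | 1.33 | 47.5 | 16.3 |
| beta | 2.50 | 29.9 | 14.4 |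
| beta | 4.00 | 17.7 | 12.1 |
| beta | 6.00 | 10.0 | 11.2 |
| beta | 8.00 | 5.1 | 10.3 |
| beta | 10.0 | 2.9 | 13.1 |
| delta | 0.500 | 70.6 | 8.4 |
| delta | 1.33 | 52.9 | 5.3 |
| delta | 2.50 | 44.0 | 4.7 |
| delta | 4.00 | 33.9 | 2.1 |
| delta | 6.00 | 30.1 | 2.4 |
| delta | 8.00 | 24.5 | 0 |
| delta | 10.0 | 23.2 | 0.2 |
| epsilon | 2.00 | 22.1 | 15.0 |
| epsilon | 4.00 | 7.8 | 10.4 |
| epsilon | 6.00 | 4.0 | 12.6 |
| epsilon | 8.00 | 1.3 | 11.5 |
| epsilon | 10.0 | 1.2 | 10.7 |

(standard deviation of a reading: 1 percentage point)

- part of the electrophile that has reacted at 12 min
- share of free nucleophile in free nucleophile and protonated nucleophile together, at 12 min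

- a species is counted by the electrophile in it: one side product counts as two
- amounts and yields of acid set free count crystals too
- given per volume of solution although it is solid: crystals
- steps under discussion: crystals <-> acid set free; electrophile + target -> side product; nucleophile + acid set free <-> protonated nucleophile; electrophile + nucleophile -> acid set free + target; nucleophile <-> dormant form
- the earlier runs do not show how much of nucleophile is bound; that part of a forecast is a guess

For the flask asked about, 120% is what we call the ceiling, the nucleophile charge over the electrophile charge: the part of the electrophile that the nucleophile can pay for at one for one. Delta, where nucleophile is the limiting reagent, has a ceiling of 81.8%, and its electrophile column flattens, with 76.8% lost in the last row. Beta has a ceiling of 180%, and its column falls on to 2.9%. Beta's target column reads 13.1% in that row, though 97.1% of the electrophile is lost, which fits the second electrophile.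

That gives the stopping end; the other end is speed. We take the rate as electrophile times nucleophile and read its constant from beta's last row. Carried to the flask, our one-for-one reckoning has the ratio of nucleophile to electrophile grow by a factor of 3.47, and so gives 93.7% reacted, under a ceiling above the whole charge.

The forecast gives 92%, a little lower than ours, and 32% for the share, adding “this part is a guess”.

The flask gives 93.9% and 15.3%.

    crystals ⇌ acid set free, rate k1*(cs1 - [acid set free]) while solid is left; crystals form when [acid set free] > cs1 (solubility = 0.130 M, k = 0.390 s⁻¹)
    electrophile + target → side product (k = 0.0240 M⁻¹ s⁻¹)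
    nucleophile + acid set free ⇌ protonated nucleophile, settled at all times (K = 3300 M⁻¹)
    electrophile + nucleophile → acid set free + target (k = 0.00780 M⁻¹ s⁻¹)
    nucleophile ⇌ dormant form (K = 1.50, k = 0.0220 s⁻¹)

The forecast's share stands 17 percentage points above the flask's, where the dormant form holds 0.206 M at 12.0 min. The flask's reacted part lies under its ceiling of 120%. The neighbour charged with 0.45 M of nucleophile has a ceiling of 30.0% and reacts 30.2%, about that figure, with 0.88% of its nucleophile still free. The flask has not come to rest: at 120 min its reacted part is >99.9%, its side product has gone from 90.3% to 97.1%, and its dormant form has gone from 0.206 M to 0.155 M.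

(The runs are simulated with made-up constants; noise was put on by code.)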